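How much starting material is left in the flask after 8.0 min, and how much partner has gone with it?

- grey: starting material 1 M; partner 0.60 M; second reagent 1.5 M (in portions, 2); run made earlier; portions every 2.0 min
- flask: starting material 1.0 M; partner 1.20 M; second reagent 1.50 M (in portions, 2); time 8.0 min; the portions of second reagent follow each other after 2.0 min, the first at the start

grey run (percent of the starting material charged)

| time / s | target / % | intermediate / % |
|---|---|---|
| 10.0 | 0 | 1.7 |
| 15.0 | 0.5 | 1.8 |
| 25.0 | 0.4 | 3.2 |
| 40.0 | 0 | 5.7 |
| 60.0 | 0.1 | 8.8 |
| 80.0 | 0.3 | 11.6 |
| 90.0 | 0.7 | 11.9 |

(scatter of a reading: 0.5 percentage points)

* the target in the flask at 8.0 min, as a percentage of the starting material charged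
* the intermediate in the flask at 8.0 min, as a percentage of the starting material charged
* the starting material in the flask at 8.0 min, as a percentage of the starting material charged
* the side product in the flask at 8.0 min, as a percentage of the starting material charged
* concentration of partner at 8.0 min, in M

- what was read earlier has a scatter of 0.5 percentage points, one standard deviation

First ask which number you must know well. I assume that starting material and partner make the intermediate. The grey run has one partner charge, so this stays an assumption. On that route, the portions of second reagent do not enter my reckoning.

Target readings reach 0.7% against a scatter of 0.5 percentage points, and I read no rate from them. On my route that step touches the intermediate, not the starting material, so you can do without it.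

Take the choice of reading first. The intermediate at 80.0 s leaves 24.9% at the end of the flask's run, and the one at 90.0 s leaves 28.1%.

Partner moves the answer further than the reading does. If it averaged 0.60 M, 49.9% would be left.

Now the number. The grey reading gives r = 0.0870 min⁻¹, the fraction converted per minute at 0.60 M of partner. Scale r to 1.20 M and you have T, the route half-time: the pseudo-first-order half-life of starting material with partner held at its charge, 3.98 min. The flask's 8.0 min is 2.01 half-times, which gives the 24.9% above. One partner per starting material would bring partner to 0.449 M, lower than its charge. So 24.9% is my reckoning with partner held at its charge, not with partner as it falls.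

The forecast makes the intermediate from second reagent instead. It gives target 15%, intermediate 42%, starting material 39%, side product 4% and partner 1.05 M. Of the side product it says: “it was not measured, so I guess a few percent”.

The flask gives target 21.9%, intermediate 25.9%, starting material 23.9%, side product 28.3% and partner 0.302 M.

    starting material + partner → intermediate (k = 0.190 M⁻¹ min⁻¹)
    second reagent + intermediate → target (k = 0.130 M⁻¹ min⁻¹)
    starting material + second reagent → side product (k = 0.0870 M⁻¹ min⁻¹)
    2 partner → self-condensation product (k = 0.0730 M⁻¹ min⁻¹)
    second reagent ⇌ dormant form (K = 1.00, k = 0.0650 min⁻¹)

In the flask, starting material stands at 23.9%, close to the reckoned 24.9%, yet partner is down to 0.302 M and side product stands at 28.3%. Take the neighbour, the same flask with 0.48 M of partner. There T is 9.96 min, so 8.0 min is 0.803 half-times and the reckoning leaves 57.3%. The neighbour's starting material stands at 37.7%, which is 20 points below that. Its side product stands at 36.6%.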